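## Analysis of the target

Gravicycle (24, C26H36O5) is a 22-membered meta,para-cyclophane made of two benzene rings, one diaryl ether oxygen and a fourteen-carbon tether. Ring A carries three substituents in an all-meta array: a free OH on C1, the ether oxygen on C3 and the first CH2 of the tether on C5, with hydrogen on C2, C4 and C6. Ring B is 3',4',5'-trioxygenated: free OH on C3' and C5', the ether oxygen on C4' between them, and on C1' the benzylic carbinol carbon, which reaches C5 of ring A through thirteen methylene groups. The only stereocentre is that carbinol carbon. It is read from the SMILES string as (R) (OH > ring B > CH2 > H), and with no second stereo element to relay from, it must be set by reagent control. The sensitive sites are the benzylic alcohol para to an aryloxy group (ionisation under acid, hydrogenolysis) and the pyrogallol-type ring B (oxidation once its phenols are free). The synthesis is hard for four reasons: the ether oxygen sits between two oxygen substituents, so a classical arylation must engage a di-ortho-substituted, electron-rich partner; ring A is a resorcinol with two different oxygens, which from a symmetric 5-alkylresorcinol would need desymmetrisation; a 22-membered ring must be closed; and three phenols must be unmasked without touching the carbinol. The feature that invites the chosen move is the ring A pattern itself: C1–OH, C3–O and C5–alkyl, with hydrogen between them, is what a vinylketene from a 3-alkylcyclobutenone gives when it is annulated with a terminal alkynyl ether. Ring A can therefore be built around the ether oxygen instead of being attached to it.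

## Retrosynthetic reasoning

24 to 23. The last bond cut is the C–H bond at the stereocentre. Reducing the prochiral aryl alkyl ketone 23 as the final step means the acid- and hydrogenolysis-sensitive carbinol never meets a Lewis acid, a hydrogenation catalyst or heat. The forward step must discriminate the two faces of a ketone flanked by an aryl ring and a methylene chain, a standard task for a chiral ruthenium transfer-hydrogenation catalyst.

23 to 22. The two O–CH3 bonds on ring B are cut at the ketone stage, where a strong Lewis acid is harmless because no benzylic C–O bond can ionise. This lets the cheap aldehyde 1 supply ring B with C4'–OH already differentiated from the C3' and C5' oxygens, and no protecting group has to be introduced.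

22 to 21 to 20. The macrocycle is opened at a C=C bond in the middle of the tether, five and six carbons away from the carbonyl carbon, i.e. ring-closing metathesis followed by hydrogenation. The cut is placed there because it is remote from both arenes, unhindered, and creates no stereochemical issue that survives hydrogenation. The forward reaction only has to favour ring closure over oligomerisation at high dilution.

20 to 10 and 15 (key disconnection). Ring A is taken apart completely at C1–C2 and C3–C4. C2 and C3, together with the ether oxygen already bonded to ring B, fall to alkynyl ether 10. C1, C4, C5 and C6, together with the ring A half of the tether, fall to cyclobutenone 15. Three things are gained: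
- no arylation of the hindered C4' oxygen is ever needed, because the oxygen is carried into ring A on the alkyne;
- the resorcinol arrives desymmetrised, with one free OH and one aryl ether;
- the two halves of the molecule are joined in the same operation.

The forward reaction must deliver one regiochemistry (OH, O-aryl and alkyl mutually meta) and must prefer the alkynyl ether over two terminal alkenes and a ketone.

10 to 9 to 6 to 3 and 4; 3 to 1 and 2. The alkynyl ether is traced to a 1,2-dichlorovinyl ether, put on the phenol oxygen of 1 with 2 in the first step, when that oxygen carries the least baggage. The ketone of 10 is reached through the racemic alcohols 6 and 9, because unveiling the alkyne needs an alkyllithium that a ketone would not survive. The alkoxide of 6 is inert, and the stereocentre is erased at 10 anyway. The C–C bond between the carbinol carbon and the chain comes from Grignard addition of 5 (from 4) to aldehyde 3.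

15 to 11 and 12. The bond between C3 of the cyclobutenone and the chain is cut. The forward step is 1,2-addition of Grignard reagent 13 (from 11) to vinylogous ester 12, followed by hydrolytic transposition, one operation from two building blocks.

## Alternatives that were turned down

Alternative 1: the textbook route. The disconnection is the C3(ring A)–O bond of the diaryl ether, closed last as the macrocyclisation after linear assembly of the tether. The forward key step would be an intramolecular Ullmann etherification of seco bromo phenol A1 (a 1-(4-bromo-3,5-dimethoxyphenyl) ketone whose C14 chain ends in a 3-benzyloxy-5-hydroxyphenyl group) to the macrocyclic ether A2. It was turned down for these reasons: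
- The bromide of A1 lies between two methoxy groups, and the copper phenoxide has to reach it across a 22-atom loop at high dilution. A slow coupling at a di-ortho-substituted carbon is thus combined with an entropically costly ring closure.
- A1 needs a statistically mono-protected 5-alkylresorcinol and a stepwise build-up of the tether.
- The key step builds one bond and nothing else, while carrying both main risks of the target.

Alternative 2: a macrocyclising benzannulation. The disconnection is the same ring A cut as in the chosen route, but with both partners tethered, so that one thermal step on A3 (the alkynyl ether of 10 joined through thirteen CH2 groups to C3 of a cyclobut-2-enone) would form ring A and the macrocycle and give 22 directly. It was turned down because A3 cannot be assembled economically: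
- the alkynyl ether is unveiled with an alkyllithium, which a cyclobutenone does not survive;
- a cyclobutenone made by ketene cycloaddition or acid-mediated transposition cannot be built in the presence of the more ketenophilic, acid-labile alkynyl ether.

Every ordering therefore costs four to six masking and redox steps, more than the two steps (metathesis and hydrogenation) it would save. The [2+2] capture would also have to compete at millimolar concentration with decomposition of the alkynyl ether.

Alternative 3: ring A carried as a saturated ring and aromatised late. The disconnection is the C3–O bond, formed as a vinylogous ester instead of a diaryl ether. The forward key step would be addition–elimination of the phenoxide of A5 (1-(4-hydroxy-3,5-dimethoxyphenyl)hex-5-en-1-one) on chloroenone A4 (3-chloro-5-(dec-9-en-1-yl)cyclohex-2-en-1-one) to give A6, then dehydrogenation of A6 to phenol 20. The C–O bond formation is credible even for the hindered phenoxide. It was turned down for these reasons: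
- A4 needs its own Michael/Claisen/decarboxylation/chlorination sequence.
- Dehydrogenating a 3-aryloxycyclohexenone needs a palladium/oxygen or halogenation–elimination protocol, which threatens the two terminal alkenes and the electron-rich ring B.
- The benzannulation delivers the same compound 20 at the phenol oxidation level in one step from a one-step fragment.

Key step: step 6

Assumptions: 3-ethoxycyclobut-2-en-1-one (12) is taken as a catalogue chemical. Macrocyclic alkene 21 is expected as an E/Z mixture, which is irrelevant because both isomers give 22.

## Route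

Step 1
Reactants: 1 4-hydroxy-3,5-dimethoxybenzaldehyde (syringaldehyde); 2 trichloroethylene
Product: 3 4-{[(E)-1,2-dichloroethenyl]oxy}-3,5-dimethoxybenzaldehyde
Conditions: K2CO3 (2 equiv), 2 (2 equiv), DMF, 70 °C
Reagents that add atoms: none
Why: Base-induced dehydrochlorination of 2 gives dichloroacetylene, to which the phenoxide adds in anti fashion to give the (E)-dichlorovinyl ether (the trichloroethylene route to alkynyl ethers); the non-enolisable aldehyde and the methyl ethers are inert to carbonate.

Step 2
Reactants: 3 4-{[(E)-1,2-dichloroethenyl]oxy}-3,5-dimethoxybenzaldehyde; 4 5-bromopent-1-ene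
Product: 6 rac-1-(4-{[(E)-1,2-dichloroethenyl]oxy}-3,5-dimethoxyphenyl)hex-5-en-1-ol, via pent-4-enylmagnesium bromide 5 (not isolated)
Conditions: 4, Mg, THF, rt; then 3, THF, −78 → 0 °C; then H2O
Reagents that add atoms: none
Why: Grignard addition to an aromatic aldehyde; the electron-poor dichlorovinyl ether does not react with an alkylmagnesium halide at or below 0 °C. The alcohol is made racemic on purpose, because this centre is oxidised in step 4 and set in step 10.

Step 3
Reactants: 6 rac-1-(4-{[(E)-1,2-dichloroethenyl]oxy}-3,5-dimethoxyphenyl)hex-5-en-1-ol
Product: 9 rac-1-[4-(ethynyloxy)-3,5-dimethoxyphenyl]hex-5-en-1-ol, via chloroethynyl ether lithium alkoxide 7 (not isolated), via dilithiated alkynyl ether 8 (not isolated)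
Conditions: n-BuLi (3.3 equiv), THF, −78 → −40 °C; then H2O, −40 °C
Reagents that add atoms: none
Why: The first equivalent of base parks the alcohol as its alkoxide, the second removes the vinylic hydrogen and expels chloride to give chloroalkyne 7, and the third effects chlorine–lithium exchange to acetylide 8, which is protonated on quenching (standard conversion of dichlorovinyl ethers into terminal alkynyl ethers). The terminal alkene and methyl ethers are inert at these temperatures.

Step 4
Reactants: 9 rac-1-[4-(ethynyloxy)-3,5-dimethoxyphenyl]hex-5-en-1-ol
Product: 10 1-[4-(ethynyloxy)-3,5-dimethoxyphenyl]hex-5-en-1-one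
Conditions: activated MnO2 (15 equiv), CH2Cl2, rt
Reagents that add atoms: none
Why: Heterogeneous MnO2 oxidation of an activated benzylic alcohol under neutral, non-aqueous conditions, which spare the acid-labile alkynyl ether and the alkene.

Step 5
Reactants: 11 10-bromodec-1-ene; 12 3-ethoxycyclobut-2-en-1-one
Product: 15 3-(dec-9-en-1-yl)cyclobut-2-en-1-one, via dec-9-enylmagnesium bromide 13 (not isolated), via cyclobutenolate adduct 14 (not isolated)
Conditions: 11, Mg, THF, rt; then 12, THF, −78 °C; then 1 M aq. HCl, 0 °C → rt
Reagents that add atoms: water, O
Why: 1,2-Addition of the Grignard reagent to the vinylogous ester, then acid hydrolysis of the enol ether and loss of the tertiary hydroxyl (a Stork–Danheiser-type transposition) put the chain on C3 of the cyclobutenone; the new carbonyl oxygen comes from water and the old one leaves as water.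

Step 6
Reactants: 10 1-[4-(ethynyloxy)-3,5-dimethoxyphenyl]hex-5-en-1-one; 15 3-(dec-9-en-1-yl)cyclobut-2-en-1-one
Product: 20 1-{4-[3-(dec-9-en-1-yl)-5-hydroxyphenoxy]-3,5-dimethoxyphenyl}hex-5-en-1-one, via vinylketene 16 (not isolated), via 4-vinylcyclobutenone 17 (not isolated), via dienylketene 18 (not isolated), via cyclohexadienone 19 (not isolated)
Conditions: 10 (1 equiv), 15 (1.5 equiv), toluene (0.4 M), 80 °C then 110 °C; then KOH, MeOH, rt
Reagents that add atoms: none
Why: Heating opens 15 reversibly by 4π-electrocyclic ring opening to vinylketene 16, which the electron-rich alkyne of 10 captures in a regioselective [2+2] cycloaddition to give 17; a second 4π opening gives dienylketene 18, 6π-electrocyclisation gives cyclohexadienone 19, and tautomerisation gives phenol 20. The closest known reaction type is the Danheiser benzannulation of 3-alkylcyclobutenones with alkoxyacetylenes, which gives 5-alkylresorcinol monoethers; here an aryloxyacetylene takes the place of the alkoxyacetylene. Ring A is the only ring closed: its C1–C2 and C3–C4 bonds come from the [2+2] step, and the six-membered ring is closed at C1–C6 by the thermal disrotatory 6π-electrocyclisation of 18. No stereocentre is formed. The step needs one regiochemical outcome, OH, O-aryl and alkyl mutually meta, and the polarisation of the partners secures it: the nucleophilic terminal carbon of the alkynyl ether bonds to the ketene carbonyl carbon, so the oxygen-bearing alkyne carbon becomes C3 and the alkyl-bearing carbon of 15 becomes C5. It also needs chemoselectivity for the alkynyl ether over the two terminal alkenes and the aryl ketone, which the far higher ketenophilicity of an alkynyl ether provides; an aryl alkynyl ether also has no β-hydrogen for the retro-ene fragmentation that limits alkyl congeners at this temperature. Aryl esters formed when 20 intercepts 16 are cleaved in the KOH/MeOH work-up, which is why 15 is used in excess.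

Step 7
Reactants: 20 1-{4-[3-(dec-9-en-1-yl)-5-hydroxyphenoxy]-3,5-dimethoxyphenyl}hex-5-en-1-one
Product: 21 macrocyclic alkene (22-membered cyclophane ketone formed by joining the two terminal alkene carbons of 20; C=C between tether carbons 5 and 6 counted from the carbonyl carbon; E/Z mixture)
Conditions: second-generation Grubbs catalyst RuCl2(=CHPh)(H2IMes)(PCy3) (5 mol%), CH2Cl2 (1 mM), 40 °C
Reagents that add atoms: none
Why: Ring-closing metathesis of two unhindered terminal alkenes to an unstrained 22-membered ring, driven by loss of ethene and favoured over oligomerisation by high dilution; the free phenol, aryl ketone and ethers are tolerated by the ruthenium carbene.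

Step 8
Reactants: 21 macrocyclic alkene
Product: 22 saturated macrocyclic ketone (ring B 3',5'-dimethyl ether of ketone 23)
Conditions: H2 (1 atm), Pd/C (10%), EtOAc, rt
Reagents that add atoms: none
Why: Heterogeneous hydrogenation of a disubstituted alkene; under neutral conditions in EtOAc the aryl ketone on the electron-rich ring is reduced far more slowly, and the diaryl ether is inert.

Step 9
Reactants: 22 saturated macrocyclic ketone
Product: 23 gravicycle ketone (22-membered cyclophane aryl ketone with free OH on C1 of ring A and on C3' and C5' of ring B)
Conditions: BBr3 (6 equiv), CH2Cl2, −78 → 0 °C; then H2O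
Reagents that add atoms: none
Why: Lewis-acid demethylation of the two aryl methyl ethers; at the ketone oxidation level there is no benzylic C–O bond to ionise, and diaryl ethers are not cleaved by BBr3.

Step 10
Reactants: 23 gravicycle ketone
Product: 24 gravicycle, (R)-configured benzylic alcohol
Conditions: RuCl[(R,R)-TsDPEN](p-cymene) (2 mol%), HCO2H/Et3N (5:2), DMF, 30 °C
Reagents that add atoms: none
Why: Noyori–Ikariya asymmetric transfer hydrogenation of an aryl alkyl ketone; the (R,R)-ligand delivers hydride to the Si face, with ring B held against the η6-arene of the catalyst by a CH/π contact, which gives the (R)-alcohol as for simple aryl alkyl ketones. The outer-sphere mechanism tolerates free meta-phenols, and the stereocentre is formed in the last step, so nothing can scramble it.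

## Compound list

1 | 4-hydroxy-3,5-dimethoxybenzaldehyde (syringaldehyde) | COc1cc(C=O)cc(OC)c1O | starting material
2 | trichloroethylene | ClC=C(Cl)Cl | starting material
3 | 4-{[(E)-1,2-dichloroethenyl]oxy}-3,5-dimethoxybenzaldehyde | COc1cc(C=O)cc(OC)c1O/C(Cl)=C\Cl | intermediate
4 | 5-bromopent-1-ene | C=CCCCBr | starting material
5 | pent-4-enylmagnesium bromide (not isolated) | C=CCCC[Mg]Br | intermediate
6 | rac-1-(4-{[(E)-1,2-dichloroethenyl]oxy}-3,5-dimethoxyphenyl)hex-5-en-1-ol | COc1cc(C(O)CCCC=C)cc(OC)c1O/C(Cl)=C\Cl | intermediate
7 | lithium 1-{4-[(chloroethynyl)oxy]-3,5-dimethoxyphenyl}hex-5-en-1-olate (not isolated) | [Li]OC(CCCC=C)c1cc(OC)c(OC#CCl)c(OC)c1 | intermediate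
8 | lithium 1-{4-[(lithioethynyl)oxy]-3,5-dimethoxyphenyl}hex-5-en-1-olate (not isolated) | [Li]OC(CCCC=C)c1cc(OC)c(OC#C[Li])c(OC)c1 | intermediate
9 | rac-1-[4-(ethynyloxy)-3,5-dimethoxyphenyl]hex-5-en-1-ol | C#COc1c(OC)cc(cc1OC)C(O)CCCC=C | intermediate
10 | 1-[4-(ethynyloxy)-3,5-dimethoxyphenyl]hex-5-en-1-one | C#COc1c(OC)cc(cc1OC)C(=O)CCCC=C | intermediate
11 | 10-bromodec-1-ene | C=CCCCCCCCCBr | starting material
12 | 3-ethoxycyclobut-2-en-1-one | CCOC1=CC(=O)C1 | starting material
13 | dec-9-enylmagnesium bromide (not isolated) | C=CCCCCCCCC[Mg]Br | intermediate
14 | bromomagnesium 1-(dec-9-en-1-yl)-3-ethoxycyclobut-2-en-1-olate (not isolated) | CCOC1=CC(CCCCCCCCC=C)(O[Mg]Br)C1 | intermediate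
15 | 3-(dec-9-en-1-yl)cyclobut-2-en-1-one | O=C1C=C(CCCCCCCCC=C)C1 | intermediate
16 | 3-methylidenetrideca-1,12-dien-1-one, vinylketene (not isolated) | O=C=CC(=C)CCCCCCCCC=C | intermediate
17 | 4-(dodeca-1,11-dien-2-yl)-3-[4-(hex-5-enoyl)-2,6-dimethoxyphenoxy]cyclobut-2-en-1-one (not isolated) | O=C1C=C(Oc2c(OC)cc(cc2OC)C(=O)CCCC=C)C1C(=C)CCCCCCCCC=C | intermediate
18 | (3E)-3-[4-(hex-5-enoyl)-2,6-dimethoxyphenoxy]-5-methylidenepentadeca-1,3,14-trien-1-one, dienylketene (not isolated) | O=C=C/C(Oc1c(OC)cc(cc1OC)C(=O)CCCC=C)=C\C(=C)CCCCCCCCC=C | intermediate
19 | 5-(dec-9-en-1-yl)-3-[4-(hex-5-enoyl)-2,6-dimethoxyphenoxy]cyclohexa-2,4-dien-1-one (not isolated) | O=C1C=C(Oc2c(OC)cc(cc2OC)C(=O)CCCC=C)C=C(CCCCCCCCC=C)C1 | intermediate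
20 | 1-{4-[3-(dec-9-en-1-yl)-5-hydroxyphenoxy]-3,5-dimethoxyphenyl}hex-5-en-1-one | Oc1cc(Oc2c(OC)cc(cc2OC)C(=O)CCCC=C)cc(CCCCCCCCC=C)c1 | intermediate
21 | macrocyclic alkene (22-membered cyclophane ketone, ring B dimethyl ether, E/Z mixture) | Oc1cc2cc(c1)Oc1c(OC)cc(cc1OC)C(=O)CCCC=CCCCCCCCC2 | intermediate
22 | saturated macrocyclic ketone (ring B dimethyl ether of 23) | Oc1cc2cc(c1)Oc1c(OC)cc(cc1OC)C(=O)CCCCCCCCCCCCC2 | intermediate
23 | gravicycle ketone | Oc1cc2cc(c1)Oc1c(O)cc(cc1O)C(=O)CCCCCCCCCCCCC2 | intermediate
24 | gravicycle, (R) | Oc1cc2cc(c1)Oc1c(O)cc(cc1O)[C@H](O)CCCCCCCCCCCCC2 | target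

## Step count and risks

Total: 10 steps. Longest linear sequence: 9 steps (steps 1–4 and 6–10 from 1); step 5 is a one-step side branch.

Least certain steps:

Step 6 (key). The most likely failure is that thermal oligomerisation of the terminal alkynyl ether outruns its [2+2] capture by the vinylketene, because the para-acyl group lowers the nucleophilicity of the alkyne. Consumption of the vinylketene by O-acylation of the product phenol would add to this. The fallback abandons ring construction and forms the diaryl ether by arylating the hindered phenol. It sets out from 13 (made from 11), 1 and 5, and returns at 23. Kumada coupling of 13 with an excess of commercial 1,3-dibromo-5-methoxybenzene (PdCl2(dppf) cat., THF) should give 1-bromo-3-(dec-9-en-1-yl)-5-methoxybenzene F1. Ullmann etherification of 1 with F1 (CuI, picolinic acid, K3PO4, DMSO, 90–110 °C) should give 4-[3-(dec-9-en-1-yl)-5-methoxyphenoxy]-3,5-dimethoxybenzaldehyde F2. Addition of 5 should give rac-1-{4-[3-(dec-9-en-1-yl)-5-methoxyphenoxy]-3,5-dimethoxyphenyl}hex-5-en-1-ol F3, and MnO2 oxidation 1-{4-[3-(dec-9-en-1-yl)-5-methoxyphenoxy]-3,5-dimethoxyphenyl}hex-5-en-1-one F4. Ring-closing metathesis as in step 7 should give the tri-O-methyl macrocyclic alkene F5, hydrogenation as in step 8 the tri-O-methyl macrocyclic ketone F6, and BBr3 (three methyl ethers) would return 23.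

Step 1. The most likely failure is slow addition of the phenoxide to dichloroacetylene. The phenoxide of 1 is flanked by two methoxy groups and delocalised into the para-formyl group, so long heating may let the dichloroacetylene decompose first. The fallback reverses the order so that a more electron-rich phenoxide is vinylated. It sets out from 1 and 5 and returns at 6. Addition of 5 (2.2 equiv, the first equivalent deprotonating the phenol) to 1 should give rac-4-(1-hydroxyhex-5-en-1-yl)-2,6-dimethoxyphenol F7, whose phenoxide is no longer a vinylogous carboxylate. Vinylation of F7 with 2 (K2CO3, DMF, 70 °C) then gives 6.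

Step 4. The most likely failure is hydration or oxidative degradation of the alkynyl ether on the oxidant surface before the benzylic alcohol is consumed. The fallback moves the oxidation behind the benzannulation, so that no oxidant meets the alkynyl ether; it also makes the alkyne more electron-rich for step 6. It sets out from 9 and returns at 20. Silylation of 9 (TBSCl, imidazole, DMF) should give rac-tert-butyl({1-[4-(ethynyloxy)-3,5-dimethoxyphenyl]hex-5-en-1-yl}oxy)dimethylsilane F8. Benzannulation of F8 with 15 under the conditions of step 6 should give rac-3-[4-(1-{[tert-butyl(dimethyl)silyl]oxy}hex-5-en-1-yl)-2,6-dimethoxyphenoxy]-5-(dec-9-en-1-yl)phenol F9. Desilylation (TBAF, THF) should give rac-3-(dec-9-en-1-yl)-5-[4-(1-hydroxyhex-5-en-1-yl)-2,6-dimethoxyphenoxy]phenol F10, and MnO2 oxidation of the benzylic alcohol returns 20.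

Step 10. The most likely failures are eroded facial selectivity, because the macrocycle and the long alkyl chain may disturb the arene–arene contact that orients the ketone; slow turnover in the presence of three phenols; and partial ionisation of the product carbinol in the formic acid medium. The fallback changes both the reductant and the substrate. It sets out from 23 and returns at 24. Silylation of the three phenols (TBSCl, imidazole, DMF) should give the tris-TBS ether of 23, F11. Corey–Bakshi–Shibata reduction ((S)-2-methyl-CBS-oxazaborolidine cat., BH3·SMe2, THF, −20 °C; aryl as the large group, (R)-alcohol expected) should give the tris-TBS ether of 24, F12. Fluoride (TBAF, THF, 0 °C) then releases 24 under non-acidic conditions.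

## Further compounds

F1 | step 6 | 1-bromo-3-(dec-9-en-1-yl)-5-methoxybenzene | COc1cc(Br)cc(CCCCCCCCC=C)c1
F2 | step 6 | 4-[3-(dec-9-en-1-yl)-5-methoxyphenoxy]-3,5-dimethoxybenzaldehyde | COc1cc(CCCCCCCCC=C)cc(Oc2c(OC)cc(C=O)cc2OC)c1
F3 | step 6 | rac-1-{4-[3-(dec-9-en-1-yl)-5-methoxyphenoxy]-3,5-dimethoxyphenyl}hex-5-en-1-ol | COc1cc(CCCCCCCCC=C)cc(Oc2c(OC)cc(cc2OC)C(O)CCCC=C)c1
F4 | step 6 | 1-{4-[3-(dec-9-en-1-yl)-5-methoxyphenoxy]-3,5-dimethoxyphenyl}hex-5-en-1-one | COc1cc(CCCCCCCCC=C)cc(Oc2c(OC)cc(cc2OC)C(=O)CCCC=C)c1
F5 | step 6 | tri-O-methyl macrocyclic alkene (ring A methyl ether of 21, E/Z mixture) | COc1cc2cc(c1)Oc1c(OC)cc(cc1OC)C(=O)CCCC=CCCCCCCCC2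
F6 | step 6 | tri-O-methyl macrocyclic ketone (ring A methyl ether of 22) | COc1cc2cc(c1)Oc1c(OC)cc(cc1OC)C(=O)CCCCCCCCCCCCC2
F7 | step 1 | rac-4-(1-hydroxyhex-5-en-1-yl)-2,6-dimethoxyphenol | COc1cc(C(O)CCCC=C)cc(OC)c1O
F8 | step 4 | rac-tert-butyl({1-[4-(ethynyloxy)-3,5-dimethoxyphenyl]hex-5-en-1-yl}oxy)dimethylsilane | C#COc1c(OC)cc(cc1OC)C(O[Si](C)(C)C(C)(C)C)CCCC=C
F9 | step 4 | rac-3-[4-(1-{[tert-butyl(dimethyl)silyl]oxy}hex-5-en-1-yl)-2,6-dimethoxyphenoxy]-5-(dec-9-en-1-yl)phenol | Oc1cc(Oc2c(OC)cc(cc2OC)C(O[Si](C)(C)C(C)(C)C)CCCC=C)cc(CCCCCCCCC=C)c1
F10 | step 4 | rac-3-(dec-9-en-1-yl)-5-[4-(1-hydroxyhex-5-en-1-yl)-2,6-dimethoxyphenoxy]phenol | Oc1cc(Oc2c(OC)cc(cc2OC)C(O)CCCC=C)cc(CCCCCCCCC=C)c1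
F11 | step 10 | tris-TBS ether of ketone 23 | CC(C)(C)[Si](C)(C)Oc1cc2cc(c1)Oc1c(O[Si](C)(C)C(C)(C)C)cc(cc1O[Si](C)(C)C(C)(C)C)C(=O)CCCCCCCCCCCCC2
F12 | step 10 | tris-TBS ether of 24, (R) | CC(C)(C)[Si](C)(C)Oc1cc2cc(c1)Oc1c(O[Si](C)(C)C(C)(C)C)cc(cc1O[Si](C)(C)C(C)(C)C)[C@H](O)CCCCCCCCCCCCC2
A1 | alternative 1 | 14-[3-(benzyloxy)-5-hydroxyphenyl]-1-(4-bromo-3,5-dimethoxyphenyl)tetradecan-1-one | O=C(CCCCCCCCCCCCCc1cc(O)cc(OCc2ccccc2)c1)c1cc(OC)c(Br)c(OC)c1
A2 | alternative 1 | macrocyclic ketone with ring A benzyl ether and ring B dimethyl ether | O=C1CCCCCCCCCCCCCc2cc(OCc3ccccc3)cc(c2)Oc2c(OC)cc1cc2OC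
A3 | alternative 2 | 3-{14-[4-(ethynyloxy)-3,5-dimethoxyphenyl]-14-oxotetradecyl}cyclobut-2-en-1-one | C#COc1c(OC)cc(cc1OC)C(=O)CCCCCCCCCCCCCC1=CC(=O)C1
A4 | alternative 3 | 3-chloro-5-(dec-9-en-1-yl)cyclohex-2-en-1-one | O=C1C=C(Cl)CC(CCCCCCCCC=C)C1
A5 | alternative 3 | 1-(4-hydroxy-3,5-dimethoxyphenyl)hex-5-en-1-one | COc1cc(C(=O)CCCC=C)cc(OC)c1O
A6 | alternative 3 | 5-(dec-9-en-1-yl)-3-[4-(hex-5-enoyl)-2,6-dimethoxyphenoxy]cyclohex-2-en-1-one | O=C1C=C(Oc2c(OC)cc(cc2OC)C(=O)CCCC=C)CC(CCCCCCCCC=C)C1
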